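**Plan**
Retrosynthesis: the lactone bond O1–C2 and the ring bond C3a–C4 are cut in one operation. This opens the butenolide and the cyclohexane together and gives an acyclic γ-hydroxy ynoate with a methallyl terminus. Further cuts are the C6 palmitate, C3a–C7a (propiolate anion + methyl ketone), C7–C7a (acyl-anion equivalent + epoxide) and C4–C5 (isopropenyl metal + epichlorohydrin).
Enabling feature: C4 is a quaternary carbon of the six-membered ring with two methyl groups, so it corresponds to the tertiary radical formed by adding H• to a methallyl CH2. It is bonded to C3a, the β-carbon of the C2 carbonyl in the five-membered ring, and the C7a oxygen lies γ to C2. C4 and C7a carry no hydrogen, so the exocyclic enoate can only isomerise E/Z.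
Forward: the C5–C6–C7 unit of epichlorohydrin is extended at C5 by the isopropenyl unit (C4), at C7 by C7a with its methyl group, then by C3a–C3–C2. The carbocycle closes first (radical, 6-exo-dig) and the lactone second, in the same step.
Stereochemistry: C6 (S) comes from (S)-epichlorohydrin and its C–O bond is never broken. C7a (R) is relayed from C6 by a 1,3-chelation-controlled acetylide addition. The key step creates no stereocentre.

Key step: step 9

Assumption: the target is the (6S,7aR) isomer encoded by the SMILES. Benzofuranone numbering of the target is used for positions in open-chain intermediates as well. The minor C7a epimer from the acetylide addition is taken to be separable by chromatography at the PMB-ether stage.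

Step 1
Reactants: 1 (S)-epichlorohydrin; 2 isopropenylmagnesium bromide
Product: 3 (2S)-1-chloro-4-methylpent-4-en-2-ol
Conditions: CuI (10 mol %), THF, −40 to −20 °C; aq. work-up
Reagents that add atoms: none
Why: Copper-catalysed Grignard opening of a terminal epoxide (SN2 at the unsubstituted ring carbon, faster than displacement of chloride) forms C4–C5 and leaves the C–O bond of the stereocentre intact, so the S centre of 1 becomes C6 of the target.

Step 2
Reactants: 3 (2S)-1-chloro-4-methylpent-4-en-2-ol
Product: 4 (2S)-2-(2-methylprop-2-en-1-yl)oxirane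
Conditions: powdered NaOH, Et2O, rt; careful distillation
Reagents that add atoms: none
Why: Intramolecular Williamson etherification (chlorohydrin to epoxide) displaces the primary chloride with the secondary alkoxide, so the stereocentre is not involved and its configuration is kept.

Step 3
Reactants: 5 2-methyl-1,3-dithiane; 4 (2S)-2-(2-methylprop-2-en-1-yl)oxirane
Product: 7 (2S)-4-methyl-1-(2-methyl-1,3-dithian-2-yl)pent-4-en-2-ol, via 2-lithio-2-methyl-1,3-dithiane 6 (not isolated)
Conditions: 5, n-BuLi, THF, −20 °C; then 4, DMPU, −20 °C to rt; aq. work-up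
Reagents that add atoms: none
Why: Corey–Seebach umpolung, in which the lithiated dithiane opens the monosubstituted epoxide at its CH2 terminus by SN2, forms C7–C7a, brings in C7a at the ketone oxidation level with its methyl group, and retains the carbinol configuration.

Step 4
Reactants: 7 (2S)-4-methyl-1-(2-methyl-1,3-dithian-2-yl)pent-4-en-2-ol
Product: 8 2-{(2S)-2-[(4-methoxybenzyl)oxy]-4-methylpent-4-en-1-yl}-2-methyl-1,3-dithiane
Conditions: NaH, PMBCl, TBAI (cat.), THF/DMF, 0 °C to rt
Reagents that add atoms: 4-methoxybenzyl chloride, COc1ccc(CCl)cc1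
Why: Williamson etherification installs a PMB ether, chosen because its basic oxygen can chelate in step 6, it blocks oxa-Michael attack of the C6 oxygen on the later ynoate, and it is removed oxidatively at neutral pH.

Step 5
Reactants: 8 2-{(2S)-2-[(4-methoxybenzyl)oxy]-4-methylpent-4-en-1-yl}-2-methyl-1,3-dithiane
Product: 9 (4S)-4-[(4-methoxybenzyl)oxy]-6-methylhept-6-en-2-one
Conditions: MeI, CaCO3, MeCN/H2O (9:1), 45 °C
Reagents that add atoms: water, O
Why: Alkylative dithiane hydrolysis (S-methylation, then capture of the thionium ion by water) is buffered by CaCO3 and uses neither an oxidant nor a halonium source, so the PMB ether, the 1,1-disubstituted alkene and the elimination-prone β-alkoxy ketone should survive.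

Step 6
Reactants: 10 methyl propiolate; 9 (4S)-4-[(4-methoxybenzyl)oxy]-6-methylhept-6-en-2-one
Product: 12 methyl (4R,6S)-4-hydroxy-6-[(4-methoxybenzyl)oxy]-4,8-dimethylnon-8-en-2-ynoate, via methyl 3-lithiopropiolate 11 (not isolated)
Conditions: 10, LiHMDS, THF, −78 °C; cannulated into 9 + MgBr2·OEt2 (3 equiv), CH2Cl2, −78 to −40 °C; aq. work-up, chromatography
Reagents that add atoms: none
Why: Chelation-controlled (Cram–Reetz 1,3-model) 1,2-addition of an acetylide, in which Mg(II) ties the ketone and PMB oxygens into a six-membered half-chair with the methallyl arm equatorial and the slim, weakly basic propiolate anion attacks axially on the face anti to that arm, sets C7a as R (1,3-anti to the C6 oxygen along the alkyne-bearing chain), while mild MgBr2 avoids the carbonyl-ene closure with the methallyl group that TiCl4-type acids would cause.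

Step 7
Reactants: 12 methyl (4R,6S)-4-hydroxy-6-[(4-methoxybenzyl)oxy]-4,8-dimethylnon-8-en-2-ynoate
Product: 13 methyl (4R,6S)-4,6-dihydroxy-4,8-dimethylnon-8-en-2-ynoate
Conditions: DDQ, CH2Cl2/pH 7 buffer (10:1), 0 °C
Reagents that add atoms: none
Why: Oxidative PMB cleavage with DDQ (hydride abstraction at the electron-rich benzylic position, then hydrolysis of the oxocarbenium ion) runs at neutral pH, where the electron-poor alkyne, the isolated alkene and the tertiary alcohol are inert, and the water present suppresses capture of the cation by the tertiary hydroxyl.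

Step 8
Reactants: 13 methyl (4R,6S)-4,6-dihydroxy-4,8-dimethylnon-8-en-2-ynoate; 14 palmitoyl chloride
Product: 15 methyl (4R,6S)-4-hydroxy-4,8-dimethyl-6-(palmitoyloxy)non-8-en-2-ynoate
Conditions: pyridine, CH2Cl2, 0 °C to rt
Reagents that add atoms: none
Why: Acylation with an acid chloride and pyridine selects the secondary C6 hydroxyl over the tertiary propargylic one on steric grounds, and omitting DMAP avoids nucleophilic attack on the ynoate.

Step 9
Reactants: 15 methyl (4R,6S)-4-hydroxy-4,8-dimethyl-6-(palmitoyloxy)non-8-en-2-ynoate
Product: 18 (−)-3-O-palmitoylloliolide, via Z-hydroxy enoate 16 (not isolated), via E-hydroxy enoate 17 (not isolated)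
Conditions: Fe(acac)3 (30 mol %), PhSiH3 (3 equiv), degassed EtOH (0.02 M), 60 °C; silica plug, then hν (300 nm), acetone, PPTS (cat.), rt
Reagents that add atoms: none
Why: Proposed new method: an iron hydride formed from Fe(acac)3 and PhSiH3 transfers a hydrogen atom to the CH2 terminus of the electron-rich methallyl group and leaves the electron-poor alkyne alone, the nucleophilic tertiary C4 radical adds to ynoate β-carbon C3a, and the α-ester vinyl radical is quenched by hydrogen-atom transfer or by Fe(II) reduction and protonation by ethanol, giving the cyclohexylidene acetates 16 and 17. The closest known reactions are the iron-catalysed reductive olefin coupling with acrylate-type acceptors (an MHAT-initiated Giese reaction) and tin-hydride 6-exo-dig cyclisations of alkyl radicals onto alkynoates, and the new element is their combination on a γ-hydroxy ynoate with lactonisation in the same operation. The carbocycle closes 6-exo-dig (C3a–C4), preferred over 7-endo-dig attack at C3 by polarity matching, ring size and the Thorpe–Ingold effect of fully substituted C7a, and the butenolide closes 5-exo-trig when the C7a hydroxyl of Z isomer 16 attacks ester carbonyl C2 and expels methanol. No stereocentre is created and no bond at C6 or C7a is broken, so both configurations pass unchanged into 18. The one selectivity the substrate does not secure is the geometry of the vinyl-radical quench, because C4 and C7a shield C3 to a similar degree, so the crude mixture is irradiated with acetone as triplet sensitiser, which interconverts 16 and 17 while only 16 is drained irreversibly into the lactone. This funnel should be clean because C4 and C7a carry no hydrogen, which rules out photochemical deconjugation of the enoate and leaves the vinyl radical only unfavourable 1,4-relationships for internal hydrogen transfer.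

**Compound list**
1 | (S)-epichlorohydrin | ClC[C@@H]1CO1 | starting material
2 | isopropenylmagnesium bromide | CC(=C)[Mg]Br | starting material
3 | (2S)-1-chloro-4-methylpent-4-en-2-ol | ClC[C@@H](O)CC(C)=C | intermediate
4 | (2S)-2-(2-methylprop-2-en-1-yl)oxirane | CC(=C)C[C@H]1CO1 | intermediate
5 | 2-methyl-1,3-dithiane | CC1SCCCS1 | starting material
6 | 2-lithio-2-methyl-1,3-dithiane | CC1([Li])SCCCS1 | intermediate
7 | (2S)-4-methyl-1-(2-methyl-1,3-dithian-2-yl)pent-4-en-2-ol | CC1(C[C@@H](O)CC(C)=C)SCCCS1 | intermediate
8 | 2-{(2S)-2-[(4-methoxybenzyl)oxy]-4-methylpent-4-en-1-yl}-2-methyl-1,3-dithiane | CC1(C[C@@H](OCc2ccc(OC)cc2)CC(C)=C)SCCCS1 | intermediate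
9 | (4S)-4-[(4-methoxybenzyl)oxy]-6-methylhept-6-en-2-one | CC(=O)C[C@@H](OCc1ccc(OC)cc1)CC(C)=C | intermediate
10 | methyl propiolate | COC(=O)C#C | starting material
11 | methyl 3-lithiopropiolate | COC(=O)C#C[Li] | intermediate
12 | methyl (4R,6S)-4-hydroxy-6-[(4-methoxybenzyl)oxy]-4,8-dimethylnon-8-en-2-ynoate | COC(=O)C#C[C@](C)(O)C[C@@H](OCc1ccc(OC)cc1)CC(C)=C | intermediate
13 | methyl (4R,6S)-4,6-dihydroxy-4,8-dimethylnon-8-en-2-ynoate | COC(=O)C#C[C@](C)(O)C[C@@H](O)CC(C)=C | intermediate
14 | palmitoyl chloride | CCCCCCCCCCCCCCCC(=O)Cl | starting material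
15 | methyl (4R,6S)-4-hydroxy-4,8-dimethyl-6-(palmitoyloxy)non-8-en-2-ynoate | COC(=O)C#C[C@](C)(O)C[C@@H](OC(=O)CCCCCCCCCCCCCCC)CC(C)=C | intermediate
16 | methyl (2Z)-[(2R,4S)-2-hydroxy-2,6,6-trimethyl-4-(palmitoyloxy)cyclohexylidene]acetate (ester cis to the carbinol carbon) | COC(=O)/C=C1/C(C)(C)C[C@H](OC(=O)CCCCCCCCCCCCCCC)C[C@@]1(C)O | intermediate
17 | methyl (2E)-[(2R,4S)-2-hydroxy-2,6,6-trimethyl-4-(palmitoyloxy)cyclohexylidene]acetate (ester cis to the gem-dimethyl carbon) | COC(=O)/C=C1\C(C)(C)C[C@H](OC(=O)CCCCCCCCCCCCCCC)C[C@@]1(C)O | intermediate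
18 | (−)-3-O-palmitoylloliolide, (6S,7aR)-4,4,7a-trimethyl-2-oxo-2,4,5,6,7,7a-hexahydro-1-benzofuran-6-yl hexadecanoate | CCCCCCCCCCCCCCCC(=O)O[C@H]1CC(C)(C)C2=CC(=O)O[C@]2(C)C1 | target

**Step count**
Total steps: 9. Longest linear sequence: 9 (1 to 18).

**Steps most likely to fail**

Step 9. Reduction of the tertiary radical may outrun ring closure. The hydride system may consume the ynoate. Hydrogen delivery to the vinyl radical may favour the non-lactonising geometry so strongly that the photochemical funnel becomes slow.
The fallback runs from 12 back to 18 and uses known reaction types only. It reverses the order of ring formation and lowers the oxidation level of the acceptor.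
- Lindlar semi-hydrogenation of 12 (H2, Pd/CaCO3–Pb, quinoline, EtOAc) should give the cis-enoate. This closes spontaneously to the butenolide (5R)-5-{(2S)-2-[(4-methoxybenzyl)oxy]-4-methylpent-4-en-1-yl}-5-methylfuran-2(5H)-one F1.
- The established iron-catalysed reductive olefin coupling is then run intramolecularly onto an alkene acceptor (Fe(acac)3, PhSiH3, EtOH, 60 °C, 6-exo-trig). It should form the same C3a–C4 bond and give the cis-fused saturated lactone (3aS,6S,7aR)-6-[(4-methoxybenzyl)oxy]-4,4,7a-trimethylhexahydro-1-benzofuran-2(3H)-one F2.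
- LDA followed by PhSeBr (THF, −78 °C) should give the convex-face selenide (3R,3aS,6S,7aR)-6-[(4-methoxybenzyl)oxy]-4,4,7a-trimethyl-3-(phenylselanyl)hexahydro-1-benzofuran-2(3H)-one F3.
- Oxidation with H2O2 and syn elimination towards the only β-hydrogen (C3a–H) restores C3=C3a in O-PMB-loliolide F4.
- DDQ then frees (−)-loliolide F5, and acylation with 14 (pyridine, DMAP, CH2Cl2) returns to 18.

Step 6. THF and the ester group of the nucleophile may compete for magnesium, so chelation is incomplete and facial selectivity erodes. Enolisation followed by β-elimination of the PMB-oxy group is a second loss channel.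
The fallback runs from 9 back to 12. It uses a nucleophile without the ester and attaches C2 afterwards.
- Ethynylmagnesium bromide is added to 9 in CH2Cl2 at −78 °C, so the magnesium of the reagent itself closes the chelate. This should give (3R,5S)-5-[(4-methoxybenzyl)oxy]-3,7-dimethyloct-7-en-1-yn-3-ol F6.
- Double deprotonation (n-BuLi, 2.2 equiv, THF, −78 °C) and CO2 should give (4R,6S)-4-hydroxy-6-[(4-methoxybenzyl)oxy]-4,8-dimethylnon-8-en-2-ynoic acid F7. The carbonate formed at the alkoxide reverts on acidification.
- Methylation with MeI and KHCO3 in DMF leads back to 12.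

Step 5. S-Methylation of the hindered 2,2-disubstituted dithiane may be slow. The longer heating this forces would allow β-elimination of the ether or migration of the alkene.
The fallback runs from 4 back to 9. It replaces the masked acyl anion by a monosubstituted alkene as the latent methyl ketone.
- Vinylmagnesium bromide with catalytic CuI opens 4 to (4R)-2-methylhepta-1,6-dien-4-ol F8. The spatial arrangement is unchanged, and the descriptor changes only through CIP ranking.
- NaH and PMBCl give (4R)-4-[(4-methoxybenzyl)oxy]-2-methylhepta-1,6-diene F9.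
- Tsuji–Wacker oxidation (PdCl2, CuCl, O2, DMF/H2O) converts only the monosubstituted alkene into the methyl ketone, leaves the 1,1-disubstituted alkene untouched, and gives 9.

**Further compounds**
F1 | step 9 | (5R)-5-{(2S)-2-[(4-methoxybenzyl)oxy]-4-methylpent-4-en-1-yl}-5-methylfuran-2(5H)-one | O=C1C=C[C@@](C)(C[C@@H](OCc2ccc(OC)cc2)CC(C)=C)O1
F2 | step 9 | (3aS,6S,7aR)-6-[(4-methoxybenzyl)oxy]-4,4,7a-trimethylhexahydro-1-benzofuran-2(3H)-one | COc1ccc(CO[C@H]2CC(C)(C)[C@@H]3CC(=O)O[C@]3(C)C2)cc1
F3 | step 9 | (3R,3aS,6S,7aR)-6-[(4-methoxybenzyl)oxy]-4,4,7a-trimethyl-3-(phenylselanyl)hexahydro-1-benzofuran-2(3H)-one | COc1ccc(CO[C@H]2CC(C)(C)[C@@H]3[C@@H]([Se]c4ccccc4)C(=O)O[C@]3(C)C2)cc1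
F4 | step 9 | O-PMB-loliolide, (6S,7aR)-6-[(4-methoxybenzyl)oxy]-4,4,7a-trimethyl-5,6,7,7a-tetrahydro-1-benzofuran-2(4H)-one | COc1ccc(CO[C@H]2CC(C)(C)C3=CC(=O)O[C@]3(C)C2)cc1
F5 | step 9 | (−)-loliolide, (6S,7aR)-6-hydroxy-4,4,7a-trimethyl-5,6,7,7a-tetrahydro-1-benzofuran-2(4H)-one | O[C@H]1CC(C)(C)C2=CC(=O)O[C@]2(C)C1
F6 | step 6 | (3R,5S)-5-[(4-methoxybenzyl)oxy]-3,7-dimethyloct-7-en-1-yn-3-ol | C#C[C@](C)(O)C[C@@H](OCc1ccc(OC)cc1)CC(C)=C
F7 | step 6 | (4R,6S)-4-hydroxy-6-[(4-methoxybenzyl)oxy]-4,8-dimethylnon-8-en-2-ynoic acid | OC(=O)C#C[C@](C)(O)C[C@@H](OCc1ccc(OC)cc1)CC(C)=C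
F8 | step 5 | (4R)-2-methylhepta-1,6-dien-4-ol | C=CC[C@@H](O)CC(C)=C
F9 | step 5 | (4R)-4-[(4-methoxybenzyl)oxy]-2-methylhepta-1,6-diene | C=CC[C@@H](OCc1ccc(OC)cc1)CC(C)=C
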